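**Retrosynthetic overview**
1. Target 19 ⇐ O-dealkylation and C3 epimerisation of cis-lactone acid 17. Compound 17 ⇐ Baeyer–Villiger fission of the C(=O)–C(OMe)2 bond of tricyclic keto ketal 15. The ketone carbon becomes the free CO2H and the ketal carbon becomes the C3 methyl ester.
2. Enabling feature: C4, C3, the C3 ester carbon, the CO2H carbon, the vinylic CH and the ester-bearing alkene carbon are the six carbons of an opened benzene ring (ring B, an isovanillate). C4 and CO2H are cis on the alkene because both were ring members. In the o-quinone monoketal form of ring B, C3 is the unsubstituted δ-carbon of the dienone and lies under the ortho carboxyl group of ring A.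
3. 15 ⇐ closure of lactone ring C by O–C3 bond formation: an enantioselective 6-endo-trig 1,6-oxa-conjugate addition within the stereocentre-free dienone acid 13.
4. 13 ⇐ PhI(OAc)2/MeOH dearomatisation of the flat biaryl phenol 11 ⇐ Suzuki–Miyaura coupling of ring A bromide 5 with ring B boronate 9.
5. Ring order: rings A and B are bought as arenes (5 from 2,4,5-trimethoxybenzoic acid through its quinone and HBr, 9 from methyl isovanillate). Ring C is formed in step 12 and ring B is opened in step 13.

Key step: step 12

Numbering: the isochromanone numbering of the target (C1 lactone carbonyl, O2, C3, C4, C4a, C5–C8, C8a) is used for all intermediates.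
Assumption: no close precedent predicts the sense of induction of the cinchona squaramide in step 12. The catalyst is used as the pseudoenantiomer that delivers the drawn configuration in a test run.

**Step 1**
Reactants: 1 2,4,5-trimethoxybenzoic acid
Product: 2 2-(trimethylsilyl)ethyl 2,4,5-trimethoxybenzoate
Conditions: Me3SiCH2CH2OH, DCC, DMAP (cat.), CH2Cl2, 0 °C to rt
Reagents that add atoms: 2-(trimethylsilyl)ethanol, C[Si](C)(C)CCO
Why: Steglich esterification of a benzoic acid with only one ortho substituent installs a fluoride-labile ester that stays distinct from the methyl esters of the target.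

**Step 2**
Reactants: 2 2-(trimethylsilyl)ethyl 2,4,5-trimethoxybenzoate
Product: 3 2-(trimethylsilyl)ethyl 4-methoxy-3,6-dioxocyclohexa-1,4-diene-1-carboxylate (ring A quinone)
Conditions: (NH4)2Ce(NO3)6 (2.5 equiv), MeCN/H2O, 0 °C, short contact, extractive work-up
Reagents that add atoms: water, O
Why: Oxidative demethylation of a para-dimethoxyarene to the p-quinone should occur at the 2- and 5-methoxy groups, the only para pair, with the quinone oxygens coming from water.

**Step 3**
Reactants: 3 ring A quinone
Product: 4 2-(trimethylsilyl)ethyl 2-bromo-3,6-dihydroxy-4-methoxybenzoate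
Conditions: 48 % aq. HBr (1.1 equiv), CHCl3, 0 °C
Reagents that add atoms: hydrogen bromide, Br
Why: In this conjugate hydrobromination of a quinone followed by enolisation, bromide should add to the only ring CH that is β to both the ester and a quinone carbonyl, because the other CH is deactivated as part of a vinylogous ester, and this places the halogen between ester and phenol where electrophilic bromination would not go.

**Step 4**
Reactants: 4 bromohydroquinone
Product: 5 2-(trimethylsilyl)ethyl 3,6-bis(benzyloxy)-2-bromo-4-methoxybenzoate
Conditions: BnBr (2.5 equiv), K2CO3, DMF, 50 °C, argon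
Reagents that add atoms: benzyl bromide, BrCc1ccccc1
Why: Williamson ether synthesis on both phenols protects the hydroquinone against reoxidation and places a bulky group at C5 that later steers the ring fusion.

**Step 5**
Reactants: 6 methyl 3-hydroxy-4-methoxybenzoate (methyl isovanillate)
Product: 7 methyl 4-methoxy-3-(methoxymethoxy)benzoate
Conditions: MOMCl, iPr2NEt, CH2Cl2, 0 °C to rt
Reagents that add atoms: chloromethyl methyl ether, COCCl
Why: O-alkylation of the phenol (acetal protection) gives a base-stable ether that can later be removed beside benzyl ethers and the silylethyl ester.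

**Step 6**
Reactants: 7 MOM ether
Product: 8 methyl 2-bromo-4-methoxy-5-(methoxymethoxy)benzoate
Conditions: NBS, MeCN, 0 °C to rt
Reagents that add atoms: N-bromosuccinimide, O=C1CCC(=O)N1Br
Why: Electrophilic aromatic bromination of a 3,4-dialkoxybenzoate should go para to the 3-alkoxy group, the known position for veratrates, under neutral conditions that spare the acetal.

**Step 7**
Reactants: 8 aryl bromide
Product: 9 methyl 4-methoxy-5-(methoxymethoxy)-2-(4,4,5,5-tetramethyl-1,3,2-dioxaborolan-2-yl)benzoate
Conditions: B2pin2, Pd(dppf)Cl2 (3 mol %), KOAc, 1,4-dioxane, 90 °C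
Reagents that add atoms: bis(pinacolato)diboron, CC1(C)OB(OC1(C)C)B1OC(C)(C)C(C)(C)O1
Why: Miyaura borylation tolerates the ortho ester and the acetal and puts boron on the less hindered coupling partner.

**Step 8**
Reactants: 5 ring A bromide; 9 ring B boronate
Product: 10 2-(trimethylsilyl)ethyl 3,6-bis(benzyloxy)-4-methoxy-2-[5-methoxy-2-(methoxycarbonyl)-4-(methoxymethoxy)phenyl]benzoate
Conditions: Pd(OAc)2 (5 mol %), SPhos (10 mol %), K3PO4, toluene/H2O, 100 °C
Reagents that add atoms: none
Why: Suzuki–Miyaura coupling with a bulky dialkylbiarylphosphine is the established way to biaryls with three ortho substituents and joins C4a to the future C4.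

**Step 9**
Reactants: 10 protected biaryl
Product: 11 2-(trimethylsilyl)ethyl 3,6-bis(benzyloxy)-2-[4-hydroxy-5-methoxy-2-(methoxycarbonyl)phenyl]-4-methoxybenzoate
Conditions: TsOH·H2O (20 mol %), MeOH/THF, 45 °C
Reagents that add atoms: none
Why: Acid-catalysed acetal exchange removes only the MOM group, since benzyl ethers, the hindered silylethyl ester and the methyl ester are inert to catalytic acid in methanol.

**Step 10**
Reactants: 11 biaryl phenol
Product: 12 2-(trimethylsilyl)ethyl 3,6-bis(benzyloxy)-2-[3,3-dimethoxy-6-(methoxycarbonyl)-4-oxocyclohexa-1,5-dien-1-yl]-4-methoxybenzoate (o-quinone monoketal)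
Conditions: PhI(OAc)2 (1.1 equiv), MeOH, 0 °C
Reagents that add atoms: methanol, CO
Why: In this oxidative dearomatisation of a 2-methoxyphenol to a masked o-benzoquinone, methanol should attack the methoxy-stabilised ortho carbon, because the para carbon is shielded by the twisted aryl group, the ring A carboxyl is masked so that para spirolactonisation cannot compete, and the bulky aryl group on the diene should slow Diels–Alder dimerisation.

**Step 11**
Reactants: 12 o-quinone monoketal ester
Product: 13 3,6-bis(benzyloxy)-2-[3,3-dimethoxy-6-(methoxycarbonyl)-4-oxocyclohexa-1,5-dien-1-yl]-4-methoxybenzoic acid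
Conditions: (Me2N)3S+ Me3SiF2− (TASF, 1.3 equiv), DMF, 0 °C; then cold 0.5 M HCl, extraction, used at once without chromatography
Reagents that add atoms: none
Why: In this fluoride-induced β-elimination of the 2-(trimethylsilyl)ethyl ester, fluoride attacks only silicon, and the fully ionised carboxylate cannot cyclise productively for want of a proton source, so the neutral acid should be obtained after a fast cold acidification.

**Step 12**
Reactants: 13 dienone acid
Product: 15 methyl (4aR,10bR)-7,10-bis(benzyloxy)-4,4,9-trimethoxy-3,6-dioxo-3,4,4a,10b-tetrahydro-6H-benzo[c]chromene-1-carboxylate (cis-fused keto ketal lactone; 3R,4R in isochromanone numbering), via lactone dienol 14 (not isolated)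
Conditions: quinidine- or quinine-derived 3,5-bis(trifluoromethyl)phenyl squaramide (10 mol %, the pseudoenantiomer that leads to the 4aR,10bR lactone), toluene, 4 Å molecular sieves, −20 °C
Reagents that add atoms: none
Why: Proposed new method: the quinuclidine nitrogen of the bifunctional catalyst deprotonates the ring A acid while the squaramide N–H bonds hold the dienone carbonyl, the carboxylate oxygen adds to the unsubstituted δ-carbon of the dienone (C3) and dienol 14 is reprotonated at the γ-carbon (C4), so that an intramolecular 1,6-oxa-conjugate addition turns a flat acid without stereocentres into the lactone with both stereocentres. The closest known reactions are the cinchona squaramide or thiourea catalysed intramolecular 1,4-oxa-Michael additions of benzoic acids to enones (phthalide synthesis), the oxa-Michael desymmetrisation of cyclohexadienones and the 1,6-oxa-additions of alcohols and phenols to dienones and quinone methides, and what is new is the carboxylic acid as 1,6-donor on an o-quinone monoketal together with the dynamic kinetic resolution of the aryl–dienone axis. Ring C closes in the 6-endo-trig mode, which the nearly perpendicular aryl–dienone axis favours because it holds a carboxyl oxygen over the π-face of C3. The catalyst fixes C3 by selecting one of the two rapidly interconverting axial conformers (carboxyl above or below ring B) and with it the face of attack, while C4 follows from C3 by axial protonation anti to the new axial C–O bond and, as C4 stays epimerisable, by the preference for the cis-fused system in which the bond from C4 to the alkene carbon is pseudo-axial and avoids the peri benzyloxy group at C5. Regioselectivity is needed against 5-exo attack at the aryl-bearing γ-carbon (no acceptor position while its neighbour is a ketal and not yet an ester), against 1,4-attack at the fully substituted ester-bearing β-carbon (hindered and reversible) and against the β,γ-unsaturated tautomer (its ester would clash with the C5 benzyloxy group). Aromatisation by loss of methanol should not intervene because the amine cannot remove the non-acidic C3–H and no acid is present to ionise the α-keto ketal.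

**Step 13**
Reactants: 15 keto ketal lactone
Product: 17 (2E)-3-[(3R,4R)-5,8-bis(benzyloxy)-6-methoxy-3-(methoxycarbonyl)-1-oxo-3,4-dihydro-1H-isochromen-4-yl]-4-methoxy-4-oxobut-2-enoic acid (cis-lactone acid), via ring-expanded acyloxy orthoester 16 (not isolated)
Conditions: mCPBA (77 %, water-wet, 1.5 equiv), CH2Cl2, 0 °C to rt; then THF/H2O, rt
Reagents that add atoms: 3-chloroperoxybenzoic acid, O=C(OO)c1cccc(Cl)c1; water, O
Why: In this Baeyer–Villiger oxidation the dialkoxy-substituted carbon should migrate in preference to the vinylic carbon while the doubly acceptor-substituted alkene stays inert to peracid, and hydrolysis of orthoester 16 leaves the former ketone carbon as free acid and the former ketal carbon as methyl ester, with C4 and CO2H cis on the alkene by ring origin and both stereocentres untouched.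

**Step 14**
Reactants: 17 cis-lactone acid
Product: 18 (2E)-3-[(3S,4R)-5,8-bis(benzyloxy)-6-methoxy-3-(methoxycarbonyl)-1-oxo-3,4-dihydro-1H-isochromen-4-yl]-4-methoxy-4-oxobut-2-enoic acid (trans-lactone acid)
Conditions: DBU (2.5 equiv), LiCl, MeCN, rt; then cold 0.5 M HCl
Reagents that add atoms: none
Why: In this thermodynamic epimerisation of an α-acyloxy ester through its lithium-chelated enolate, C3–H should be the only enolisable C–H once the side-chain acid is a carboxylate and C4–H lies pseudo-equatorial near the arene plane, and the equilibrium should favour the trans isomer with the C3 ester and the C4 alkenyl group anti and pseudo-axial while C4 keeps its configuration.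

**Step 15**
Reactants: 18 trans-lactone acid
Product: 19 (2E)-3-[(3S,4R)-5,6,8-trihydroxy-3-(methoxycarbonyl)-1-oxo-3,4-dihydro-1H-isochromen-4-yl]-4-methoxy-4-oxobut-2-enoic acid (target)
Conditions: BBr3 (8 equiv), C6HMe5 (6 equiv), CH2Cl2, −78 to −10 °C; then H2O, argon, acidic work-up
Reagents that add atoms: none
Why: Lewis acid cleavage of aryl alkyl ethers with a cation scavenger should remove the two benzyl ethers and the methyl ether next to the resulting boron phenolate at low temperature, where aliphatic methyl esters, the lactone and the alkene survive, without a base or a reductant that could touch C3, C4 or the double bond.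

**Compound list**
1 | 2,4,5-trimethoxybenzoic acid | COc1cc(OC)c(C(=O)O)cc1OC | starting material
2 | 2-(trimethylsilyl)ethyl 2,4,5-trimethoxybenzoate | COc1cc(OC)c(C(=O)OCC[Si](C)(C)C)cc1OC | intermediate
3 | 2-(trimethylsilyl)ethyl 4-methoxy-3,6-dioxocyclohexa-1,4-diene-1-carboxylate | COC1=CC(=O)C(C(=O)OCC[Si](C)(C)C)=CC1=O | intermediate
4 | 2-(trimethylsilyl)ethyl 2-bromo-3,6-dihydroxy-4-methoxybenzoate | COc1cc(O)c(C(=O)OCC[Si](C)(C)C)c(Br)c1O | intermediate
5 | 2-(trimethylsilyl)ethyl 3,6-bis(benzyloxy)-2-bromo-4-methoxybenzoate | COc1cc(OCc2ccccc2)c(C(=O)OCC[Si](C)(C)C)c(Br)c1OCc1ccccc1 | intermediate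
6 | methyl 3-hydroxy-4-methoxybenzoate | COC(=O)c1ccc(OC)c(O)c1 | starting material
7 | methyl 4-methoxy-3-(methoxymethoxy)benzoate | COCOc1cc(C(=O)OC)ccc1OC | intermediate
8 | methyl 2-bromo-4-methoxy-5-(methoxymethoxy)benzoate | COCOc1cc(C(=O)OC)c(Br)cc1OC | intermediate
9 | methyl 4-methoxy-5-(methoxymethoxy)-2-(pinacolboryl)benzoate | COCOc1cc(C(=O)OC)c(B2OC(C)(C)C(C)(C)O2)cc1OC | intermediate
10 | MOM-protected biaryl diester | COCOc1cc(C(=O)OC)c(cc1OC)-c1c(OCc2ccccc2)c(OC)cc(OCc2ccccc2)c1C(=O)OCC[Si](C)(C)C | intermediate
11 | biaryl phenol | COC(=O)c1cc(O)c(OC)cc1-c1c(OCc2ccccc2)c(OC)cc(OCc2ccccc2)c1C(=O)OCC[Si](C)(C)C | intermediate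
12 | o-quinone monoketal, silylethyl ester | COC(=O)C1=CC(=O)C(OC)(OC)C=C1c1c(OCc2ccccc2)c(OC)cc(OCc2ccccc2)c1C(=O)OCC[Si](C)(C)C | intermediate
13 | o-quinone monoketal, free ring A acid | COC(=O)C1=CC(=O)C(OC)(OC)C=C1c1c(OCc2ccccc2)c(OC)cc(OCc2ccccc2)c1C(=O)O | intermediate
14 | lactone dienol (C3 R, C4 sp2), not isolated | COC(=O)C(C=C3O)=C1c2c(OCc4ccccc4)c(OC)cc(OCc4ccccc4)c2C(=O)O[C@H]1C3(OC)OC | intermediate
15 | cis-fused keto ketal lactone (4aR,10bR) | COC(=O)C(=CC3=O)[C@H]1c2c(OCc4ccccc4)c(OC)cc(OCc4ccccc4)c2C(=O)O[C@H]1C3(OC)OC | intermediate
16 | ring-expanded seven-membered acyloxy orthoester, not isolated | COC(=O)C(=CC(=O)O3)[C@H]1c2c(OCc4ccccc4)c(OC)cc(OCc4ccccc4)c2C(=O)O[C@H]1C3(OC)OC | intermediate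
17 | cis-lactone acid (3R,4R), E alkene | COC(=O)/C(=C/C(=O)O)[C@H]1c2c(OCc3ccccc3)c(OC)cc(OCc3ccccc3)c2C(=O)O[C@H]1C(=O)OC | intermediate
18 | trans-lactone acid (3S,4R), E alkene | COC(=O)/C(=C/C(=O)O)[C@H]1c2c(OCc3ccccc3)c(OC)cc(OCc3ccccc3)c2C(=O)O[C@@H]1C(=O)OC | intermediate
19 | CNP0546035.1 (3S,4R), E alkene | COC(=O)/C(=C/C(=O)O)[C@H]1c2c(O)c(O)cc(O)c2C(=O)O[C@@H]1C(=O)OC | target

**Step count:** 15 steps in total. The longest linear sequence is 12 steps (steps 1–4 and 8–15).

**Steps most likely to fail**

Step 12. The cyclisation may run uncatalysed and without facial control, the oxygen may add at another acceptor carbon, or the addition may revert.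
- The fallback sets out from 12, comes back at 15, and uses known reactions only.
- A copper-catalysed enantioselective 1,6-boryl conjugate addition to the dienone (CuCl, NaOtBu, the appropriate DTBM-Segphos enantiomer, B2pin2, MeOH, THF) should give the allylic boronate F1 with the C3 centre set by the ligand.
- NaBO3·4H2O should oxidise the C–B bond with retention to the allylic alcohol F2.
- TASF followed by cold acid should free the hydroxy acid F3.
- A Shiina lactonisation (2-methyl-6-nitrobenzoic anhydride, DMAP) should close ring C at the acyl carbon, with retention at C3, to the β,γ-unsaturated keto lactone F4.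
- Et3N in CH2Cl2 should then move the double bond into conjugation and set C4 under the same thermodynamic control as in the main route, which gives 15.

Step 13. Peracid addition to the conjugated ketone may be too slow, the vinylic carbon may migrate, or methyl transfer during collapse of the orthoester may lead to loss of the free acid.
- The fallback sets out from 15 and comes back at 17.
- Luche reduction (NaBH4, CeCl3·7H2O, MeOH, −78 °C) should give the allylic alcohol F5, and either carbinol epimer serves.
- Aqueous trifluoroacetic acid should hydrolyse the ketal, which no longer stands next to a carbonyl group, to the α-hydroxy ketone F6, which is carried on at once.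
- Pb(OAc)4 in MeOH/benzene should cleave the methanol hemiketal in the glycol manner to the ester aldehyde F7.
- Pinnick oxidation (NaClO2, NaH2PO4, 2-methyl-2-butene) of the enal should then give 17 with the same acid/ester differentiation.

Step 14. Enolisation at C3 may be too slow, or deprotonation at C4 may compete, which would cause β-elimination of the lactone carboxylate or erosion of enantiomeric purity.
- The fallback sets out from 13, comes back at 18, and replaces carbanion chemistry at C3 by radical chemistry at C4.
- Step 12 run with the other pseudoenantiomer of the catalyst should give the mirror-image keto ketal lactone F8.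
- The conditions of step 13 should convert it into the (3S,4S) cis-lactone acid F9, in which C3 already has the target configuration.
- A thiyl radical (PhSH catalytic, AIBN, benzene, 80 °C) should abstract and return the weakest hydrogen, the allylic and benzylic C4–H, reversibly.
- C4 should thereby equilibrate to the more stable trans isomer 18 without any anion that could expel the carboxylate.

**Further compounds**
F1 | step 12 | allylic boronate, β,γ-unsaturated keto ketal, boron-bearing carbon configured as C3 of 15 | COC(=O)C1=C(c2c(OCc3ccccc3)c(OC)cc(OCc3ccccc3)c2C(=O)OCC[Si](C)(C)C)[C@@H](B2OC(C)(C)C(C)(C)O2)C(OC)(OC)C(=O)C1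
F2 | step 12 | allylic alcohol from F1, same configuration | COC(=O)C1=C(c2c(OCc3ccccc3)c(OC)cc(OCc3ccccc3)c2C(=O)OCC[Si](C)(C)C)[C@@H](O)C(OC)(OC)C(=O)C1
F3 | step 12 | hydroxy acid from F2 | COC(=O)C1=C(c2c(OCc3ccccc3)c(OC)cc(OCc3ccccc3)c2C(=O)O)[C@@H](O)C(OC)(OC)C(=O)C1
F4 | step 12 | β,γ-unsaturated keto lactone (keto tautomer of 14) | COC(=O)C(CC3=O)=C1c2c(OCc4ccccc4)c(OC)cc(OCc4ccccc4)c2C(=O)O[C@H]1C3(OC)OC
F5 | step 13 | allylic alcohol from 15, carbinol centre either way | COC(=O)C(=CC3O)[C@H]1c2c(OCc4ccccc4)c(OC)cc(OCc4ccccc4)c2C(=O)O[C@H]1C3(OC)OC
F6 | step 13 | α-hydroxy ketone from F5 | COC(=O)C(=CC3O)[C@H]1c2c(OCc4ccccc4)c(OC)cc(OCc4ccccc4)c2C(=O)O[C@H]1C3=O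
F7 | step 13 | cis-lactone ester aldehyde (3R,4R), E alkene | COC(=O)/C(=C/C=O)[C@H]1c2c(OCc3ccccc3)c(OC)cc(OCc3ccccc3)c2C(=O)O[C@H]1C(=O)OC
F8 | step 14 | mirror image of 15 (4aS,10bS) | COC(=O)C(=CC3=O)[C@@H]1c2c(OCc4ccccc4)c(OC)cc(OCc4ccccc4)c2C(=O)O[C@@H]1C3(OC)OC
F9 | step 14 | cis-lactone acid (3S,4S), E alkene | COC(=O)/C(=C/C(=O)O)[C@@H]1c2c(OCc3ccccc3)c(OC)cc(OCc3ccccc3)c2C(=O)O[C@@H]1C(=O)OC
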